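**Plan**

- Retrosynthetic cuts: first the ester bond O6–C(=O) (to diol 16 and acid chloride 20); then the C4–O bond, traced back to the axial C4–H bond through a six-membered 4,6-carbonate built from a carbamate on O6; then C12–H back to C12–O, the C6 configuration and the C3 methylene back to the lactone and ketone of (−)-α-santonin. No skeletal C–C bond is cut.
- Enabling feature (eudesmane numbering: ring A = C1–C5 with C10, ring B = C5–C10, C14 the methyl on C10, C15 the methyl on C4, C11/C12 the side chain on C7): on the trans-fused decalin the oxygens on C4 and C6 are both axial on the β face and flank the ring-fusion carbon C5. A carbamate on O6 therefore lies over the axial 4β-H of the 4-deoxy compound, and its carbonyl oxygen can close onto C4.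
- Forward order: rings A and B come intact from santonin. Ring A is saturated and freed of the C3 oxygen, the lactone is reduced, C6 is inverted, the temporary ring O6–C(=O)–O4 is closed in the key step, C12 is reduced to methyl, and the cinnamoyl unit is attached last.
- Stereochemistry: C7 and C10 from santonin; 5α-H from hydrogenation and the equatorial C15 methyl (4β-H) from equilibration; 6β-O from hydride attack opposite the axial C14 methyl; 4β-O from the O6 tether; the E olefin from the acid.
- C12 is carried as its mesylate through the key step. The tertiary C11–H of a free isopropyl group is an equally placed γ-hydrogen of O6 and would be expected to compete for the nitrogen radical; a sulfonate on C12 deactivates it and is removed afterwards by hydride together with the carbonate.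

Key step: step 8

**Route**

Step 1
Reactants: 1 (−)-α-santonin
Product: 3 α-tetrahydrosantonin (11S-3-oxo-4βH,5αH-eudesmano-12,6α-lactone), via 4-epi-tetrahydrosantonin 2 (not isolated)
Conditions: H2 (1 atm), Pd/C, EtOAc, rt; filter; HCl (cat.), EtOH, rt
Reagents that add atoms: none
Why: Catalytic hydrogenation adds H2 syn to the α face of both ring A olefins (opposite the axial C14 methyl) and so sets the 5α-H of the trans-decalin, and acid-catalysed epimerisation through the C3 enol then turns the first-formed axial 4β-methyl into the equatorial 4α-methyl, which leaves the 4β-H axial.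

Step 2
Reactants: 3 α-tetrahydrosantonin
Product: 4 3,3-ethylenedithioketal of α-tetrahydrosantonin
Conditions: HSCH2CH2SH, BF3·OEt2, AcOH, rt
Reagents that add atoms: ethane-1,2-dithiol, SCCS
Why: Lewis-acid-promoted dithioketalisation takes place at the only ketone, the lactone is inert and the equatorial C15 methyl is already the thermodynamic epimer.

Step 3
Reactants: 4 dithioketal
Product: 5 (11S)-4βH,5αH-eudesmano-12,6α-lactone
Conditions: Raney Ni, EtOH, reflux
Reagents that add atoms: none
Why: Raney nickel desulfurisation (Mozingo reduction) hydrogenolyses both C–S bonds and leaves C3 as a methylene group without touching the lactone or any stereocentre.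

Step 4
Reactants: 5 lactone
Product: 6 (11S)-4βH,5αH-eudesmane-6α,12-diol
Conditions: LiAlH4, THF, 0 °C to rt; aq. NaOH work-up
Reagents that add atoms: none
Why: LiAlH4 reduction of the γ-lactone gives the 1,4-diol and changes no stereocentre.

Step 5
Reactants: 6 diol
Product: 7 (11S)-6α-hydroxy-4βH,5αH-eudesman-12-yl methanesulfonate
Conditions: MsCl (1.1 equiv), pyridine, CH2Cl2, −10 °C; cold work-up, used at once
Reagents that add atoms: methanesulfonyl chloride (MsCl), CS(=O)(=O)Cl
Why: Selective sulfonylation should occur at the primary C12 hydroxyl because the 6α-hydroxyl is flanked by C5, C7 and the peri C15 methyl, and the mesylate serves later both as electron-withdrawing neighbour of C11–H and as leaving group.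

Step 6
Reactants: 7 hydroxy mesylate
Product: 8 (11S)-6-oxo-4βH,5αH-eudesman-12-yl methanesulfonate
Conditions: Dess–Martin periodinane, CH2Cl2, 0 °C to rt
Reagents that add atoms: none
Why: Dess–Martin oxidation of the secondary alcohol runs without base, so the α-stereocentres C5 and C7 (both already in their preferred configuration) are not enolised and the mesylate is not displaced.

Step 7
Reactants: 8 keto mesylate; 9 2,2,2-trifluoroethyl isocyanate
Product: 11 (11S)-12-(methanesulfonyloxy)-4βH,5αH-eudesman-6β-yl N-(2,2,2-trifluoroethyl)carbamate, via lithium 6β-alkoxide 10 (not isolated)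
Conditions: LiBH(s-Bu)3 (1.1 equiv), THF, −78 °C; then CF3CH2NCO (1.5 equiv), −78 to −40 °C; AcOH quench at −78 °C
Reagents that add atoms: none
Why: Hydride reduction by the bulky trialkylborohydride should come from the α face (equatorial attack, since the axial approach on the β face is blocked by the syn-axial C14 methyl) and give the axial 6β-alkoxide, which is trapped cold by nucleophilic addition to the isocyanate (carbamoylation) before it can displace the C12 mesylate.

Step 8
Reactants: 11 carbamate
Product: 15 (11S)-12-(methanesulfonyloxy)-5αH-eudesmane-4β,6β-diyl carbonate, via N-bromocarbamate 12 (not isolated), via C4 bromide 13 (not isolated), via cyclic iminocarbonate 14 (not isolated)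
Conditions: CH3CO2Br, CH2Cl2, 0 °C, dark; CBr4, PhCF3, visible light, rt; Ag2CO3, CH2Cl2, rt; AcOH, H2O, THF, rt
Reagents that add atoms: water, O
Why: N-Bromination and light-induced homolysis of the N–Br bond give an electrophilic carbamate nitrogen radical that takes the axial C4–H by 1,6-hydrogen atom transfer through a seven-membered transition state; the C4 radical picks up bromine from CBr4 or another N–Br molecule in a chain, Ag2CO3 ionises the tertiary bromide so that the carbamate carbonyl oxygen closes onto C4, and aqueous acetic acid hydrolyses the iminocarbonate to the carbonate. The closest known reaction type is the Hofmann–Löffler–Freytag-type 1,3-diol synthesis from N-bromo trifluoroethylcarbamates at tertiary C–H bonds. The six-membered ring O6–C(=O)–O4 across C4–C5–C6 closes by 6-exo attack of the tethered oxygen on the planar C4 cation, which is possible because O6 and the 4β position are 1,3-diaxial on the trans-decalin. The new C4 stereocentre (oxygen β, C15 methyl α) is fixed by the tether from O6 whatever the configuration of the bromide. The step needs site selectivity among the γ-hydrogens of O6: the tertiary C11–H is switched off by the polar effect of the adjacent C12 mesylate, the syn-axial C8–H is secondary and the C14 hydrogens are primary and further away, which should leave the tertiary syn-axial C4–H as the preferred site.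

Step 9
Reactants: 15 carbonate mesylate
Product: 16 5αH-eudesmane-4β,6β-diol
Conditions: LiEt3BH (6 equiv), THF, 0 °C to rt; aq. NaOH work-up
Reagents that add atoms: none
Why: LiEt3BH displaces the primary mesylate by SN2 hydride transfer (C12 becomes the second methyl of the isopropyl group) and reductively cleaves the carbonate at its acyl C–O bonds, so the configurations at C4 and C6 are retained.

Step 10
Reactants: 17 (E)-3-hydroxycinnamic acid
Product: 19 (E)-3-(tert-butyldimethylsilyloxy)cinnamic acid, via bis-silylated silyl ester 18 (not isolated)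
Conditions: TBSCl (2.4 equiv), imidazole, DMF, rt; then AcOH/H2O/THF, rt
Reagents that add atoms: tert-butyldimethylsilyl chloride (TBSCl), CC(C)(C)[Si](C)(C)Cl
Why: Silylation of phenol and acid followed by selective hydrolysis of the labile silyl ester leaves the aryl silyl ether and the E olefin untouched.

Step 11
Reactants: 19 silyl-protected acid
Product: 20 (E)-3-(tert-butyldimethylsilyloxy)cinnamoyl chloride
Conditions: (COCl)2, DMF (cat.), CH2Cl2, 0 °C to rt; concentrate
Reagents that add atoms: oxalyl chloride, O=C(Cl)C(=O)Cl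
Why: Acid chloride formation through the chloroiminium species from oxalyl chloride and DMF is anhydrous and should spare the aryl silyl ether.

Step 12
Reactants: 16 diol; 20 acid chloride
Product: 21 4β-hydroxy-5αH-eudesman-6β-yl (E)-3-(tert-butyldimethylsilyloxy)cinnamate
Conditions: Et3N, DMAP, CH2Cl2, rt to 40 °C
Reagents that add atoms: none
Why: DMAP-catalysed acylation through the acylpyridinium ion should take the secondary 6β-hydroxyl, the tertiary 4β-hydroxyl being far less reactive, and no carbinol centre is touched.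

Step 13
Reactants: 21 silyl-protected ester
Product: 22 4β-hydroxy-5αH-eudesman-6β-yl (E)-3-hydroxycinnamate (target)
Conditions: Bu4NF, AcOH, THF, 0 °C
Reagents that add atoms: none
Why: Fluoride desilylation of the aryl silyl ether, buffered by acetic acid, should leave the cinnamate ester on O6 and the tertiary alcohol unchanged.

**Compound list**

1 | (−)-α-santonin | C[C@H]1[C@@H]2CC[C@@]3(C)C=CC(=O)C(C)=C3[C@H]2OC1=O | starting material
2 | 4-epi-tetrahydrosantonin (axial 4β-methyl, 5α-H) | C[C@H]1[C@@H]2CC[C@@]3(C)CCC(=O)[C@H](C)[C@@H]3[C@H]2OC1=O | intermediate (not isolated)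
3 | α-tetrahydrosantonin, (11S)-3-oxo-4βH,5αH-eudesmano-12,6α-lactone | C[C@H]1[C@@H]2CC[C@@]3(C)CCC(=O)[C@@H](C)[C@@H]3[C@H]2OC1=O | intermediate
4 | 3,3-ethylenedithioketal of 3 | C[C@H]1[C@@H]2CC[C@@]3(C)CCC4(SCCS4)[C@@H](C)[C@@H]3[C@H]2OC1=O | intermediate
5 | (11S)-4βH,5αH-eudesmano-12,6α-lactone | C[C@H]1[C@@H]2CC[C@@]3(C)CCC[C@@H](C)[C@@H]3[C@H]2OC1=O | intermediate
6 | (11S)-4βH,5αH-eudesmane-6α,12-diol | C[C@H](CO)[C@@H]1CC[C@@]2(C)CCC[C@@H](C)[C@@H]2[C@H]1O | intermediate
7 | (11S)-6α-hydroxy-4βH,5αH-eudesman-12-yl methanesulfonate | C[C@H](COS(C)(=O)=O)[C@@H]1CC[C@@]2(C)CCC[C@@H](C)[C@@H]2[C@H]1O | intermediate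
8 | (11S)-6-oxo-4βH,5αH-eudesman-12-yl methanesulfonate | C[C@H](COS(C)(=O)=O)[C@@H]1CC[C@@]2(C)CCC[C@@H](C)[C@@H]2C1=O | intermediate
9 | 2,2,2-trifluoroethyl isocyanate | O=C=NCC(F)(F)F | starting material
10 | lithium (11S)-12-(methanesulfonyloxy)-4βH,5αH-eudesman-6β-olate | C[C@H](COS(C)(=O)=O)[C@@H]1CC[C@@]2(C)CCC[C@@H](C)[C@@H]2[C@@H]1[O-].[Li+] | intermediate (not isolated)
11 | (11S)-12-(methanesulfonyloxy)-4βH,5αH-eudesman-6β-yl N-(2,2,2-trifluoroethyl)carbamate | C[C@H](COS(C)(=O)=O)[C@@H]1CC[C@@]2(C)CCC[C@@H](C)[C@@H]2[C@@H]1OC(=O)NCC(F)(F)F | intermediate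
12 | N-bromo derivative of 11 | C[C@H](COS(C)(=O)=O)[C@@H]1CC[C@@]2(C)CCC[C@@H](C)[C@@H]2[C@@H]1OC(=O)N(Br)CC(F)(F)F | intermediate (not isolated)
13 | 4-bromo derivative of 11 (C4 configuration not defined) | C[C@H](COS(C)(=O)=O)[C@@H]1CC[C@@]2(C)CCCC(C)(Br)[C@@H]2[C@@H]1OC(=O)NCC(F)(F)F | intermediate (not isolated)
14 | 4β,6β-cyclic N-(2,2,2-trifluoroethyl)iminocarbonate | C[C@H](COS(C)(=O)=O)[C@@H]1CC[C@@]2(C)CCC[C@]3(C)OC(=NCC(F)(F)F)O[C@H]1[C@H]23 | intermediate (not isolated)
15 | (11S)-12-(methanesulfonyloxy)-5αH-eudesmane-4β,6β-diyl carbonate | C[C@H](COS(C)(=O)=O)[C@@H]1CC[C@@]2(C)CCC[C@]3(C)OC(=O)O[C@H]1[C@H]23 | intermediate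
16 | 5αH-eudesmane-4β,6β-diol (C15 methyl α) | CC(C)[C@@H]1CC[C@@]2(C)CCC[C@](C)(O)[C@@H]2[C@@H]1O | intermediate
17 | (E)-3-hydroxycinnamic acid | O=C(O)/C=C/c1cccc(O)c1 | starting material
18 | tert-butyldimethylsilyl (E)-3-(tert-butyldimethylsilyloxy)cinnamate | CC(C)(C)[Si](C)(C)OC(=O)/C=C/c1cccc(O[Si](C)(C)C(C)(C)C)c1 | intermediate (not isolated)
19 | (E)-3-(tert-butyldimethylsilyloxy)cinnamic acid | O=C(O)/C=C/c1cccc(O[Si](C)(C)C(C)(C)C)c1 | intermediate
20 | (E)-3-(tert-butyldimethylsilyloxy)cinnamoyl chloride | O=C(Cl)/C=C/c1cccc(O[Si](C)(C)C(C)(C)C)c1 | intermediate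
21 | 4β-hydroxy-5αH-eudesman-6β-yl (E)-3-(tert-butyldimethylsilyloxy)cinnamate | CC(C)[C@@H]1CC[C@@]2(C)CCC[C@](C)(O)[C@@H]2[C@@H]1OC(=O)/C=C/c1cccc(O[Si](C)(C)C(C)(C)C)c1 | intermediate
22 | 4β-hydroxy-5αH-eudesman-6β-yl (E)-3-hydroxycinnamate | CC(C)[C@@H]1CC[C@@]2(C)CCC[C@](C)(O)[C@@H]2[C@@H]1OC(=O)/C=C/c1cccc(O)c1 | target

**Step count**

Total: 13 steps. Longest linear sequence: 11 steps (steps 1–9, 12 and 13); the side chain takes two steps (10 and 11).

**Steps most likely to fail**

Step 8. Hydrogen abstraction may not stay at C4–H (residual transfer from C11–H or from the syn-axial C8–H). The C4 cation may also lose a proton or take a hydride from C5 faster than the carbamate oxygen closes. The fallback sets out from 11 and returns at 16. Methyl(trifluoromethyl)dioxirane in CH2Cl2/1,1,1-trifluoroacetone at −20 to 0 °C inserts oxygen with retention into a tertiary C–H bond. C4–H is the only tertiary C–H not next to an oxygen-bearing carbon, so this should give (11S)-4β-hydroxy-12-(methanesulfonyloxy)-5αH-eudesman-6β-yl N-(2,2,2-trifluoroethyl)carbamate F1. LiEt3BH in THF at 0 °C then turns C12–OMs into methyl while O6 is still blocked, giving 4β-hydroxy-5αH-eudesman-6β-yl N-(2,2,2-trifluoroethyl)carbamate F2. KOH in aqueous EtOH at reflux removes the carbamate and gives diol 16.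

Step 7. The 6β-alkoxide may displace the C12 mesylate (closure to a cyclic ether) before the isocyanate traps it, or the lithiated carbamate may add to a second isocyanate. The fallback sets out from 6 and returns at 11, keeping C12 as a non-leaving acetate while the C6 oxygen is free. Ac2O (1.1 equiv) and pyridine at 0 °C acylate the primary hydroxyl to (11S)-6α-hydroxy-4βH,5αH-eudesman-12-yl acetate F3. Dess–Martin oxidation gives (11S)-6-oxo-4βH,5αH-eudesman-12-yl acetate F4. LiBH(s-Bu)3 at −78 °C with a cold AcOH quench gives (11S)-6β-hydroxy-4βH,5αH-eudesman-12-yl acetate F5. CF3CH2NCO with pyridine and catalytic DMAP in ClCH2CH2Cl at 50 °C gives (11S)-12-acetoxy-4βH,5αH-eudesman-6β-yl N-(2,2,2-trifluoroethyl)carbamate F6. K2CO3 in MeOH at 0 °C removes the acetate to give (11S)-12-hydroxy-4βH,5αH-eudesman-6β-yl N-(2,2,2-trifluoroethyl)carbamate F7, and MsCl in pyridine at 0 °C gives 11.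

Step 9. The carbonate may be cleaved before hydride has displaced the mesylate, so that the freed 6β-alkoxide closes onto C12 to a cis-fused tetrahydrofuran. The fallback sets out from 15 and returns at 16, removing the C12 oxygen by a radical path while the carbonate still masks both oxygens. NaI in butanone at 80 °C (Finkelstein exchange) gives (11S)-12-iodo-5αH-eudesmane-4β,6β-diyl carbonate F8. Bu3SnH with catalytic AIBN in toluene at 80 °C gives 5αH-eudesmane-4β,6β-diyl carbonate F9. K2CO3 in MeOH at rt then opens the carbonate to diol 16.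

**Further compounds**

F1 | step 8 | (11S)-4β-hydroxy-12-(methanesulfonyloxy)-5αH-eudesman-6β-yl N-(2,2,2-trifluoroethyl)carbamate | C[C@H](COS(C)(=O)=O)[C@@H]1CC[C@@]2(C)CCC[C@](C)(O)[C@@H]2[C@@H]1OC(=O)NCC(F)(F)F
F2 | step 8 | 4β-hydroxy-5αH-eudesman-6β-yl N-(2,2,2-trifluoroethyl)carbamate | CC(C)[C@@H]1CC[C@@]2(C)CCC[C@](C)(O)[C@@H]2[C@@H]1OC(=O)NCC(F)(F)F
F3 | step 7 | (11S)-6α-hydroxy-4βH,5αH-eudesman-12-yl acetate | C[C@H](COC(C)=O)[C@@H]1CC[C@@]2(C)CCC[C@@H](C)[C@@H]2[C@H]1O
F4 | step 7 | (11S)-6-oxo-4βH,5αH-eudesman-12-yl acetate | C[C@H](COC(C)=O)[C@@H]1CC[C@@]2(C)CCC[C@@H](C)[C@@H]2C1=O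
F5 | step 7 | (11S)-6β-hydroxy-4βH,5αH-eudesman-12-yl acetate | C[C@H](COC(C)=O)[C@@H]1CC[C@@]2(C)CCC[C@@H](C)[C@@H]2[C@@H]1O
F6 | step 7 | (11S)-12-acetoxy-4βH,5αH-eudesman-6β-yl N-(2,2,2-trifluoroethyl)carbamate | C[C@H](COC(C)=O)[C@@H]1CC[C@@]2(C)CCC[C@@H](C)[C@@H]2[C@@H]1OC(=O)NCC(F)(F)F
F7 | step 7 | (11S)-12-hydroxy-4βH,5αH-eudesman-6β-yl N-(2,2,2-trifluoroethyl)carbamate | C[C@H](CO)[C@@H]1CC[C@@]2(C)CCC[C@@H](C)[C@@H]2[C@@H]1OC(=O)NCC(F)(F)F
F8 | step 9 | (11S)-12-iodo-5αH-eudesmane-4β,6β-diyl carbonate | C[C@H](CI)[C@@H]1CC[C@@]2(C)CCC[C@]3(C)OC(=O)O[C@H]1[C@H]23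
F9 | step 9 | 5αH-eudesmane-4β,6β-diyl carbonate | CC(C)[C@@H]1CC[C@@]2(C)CCC[C@]3(C)OC(=O)O[C@H]1[C@H]23
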